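**Plan**
1. Quinone ring numbering: C1' (C=O), C2' (OH), C3' (bears C11H2), C4' (C=O), C5' (OMe), C6' (H). Its four different groups sit in a fixed ring order on a neopentyl CH2 (C11 on quaternary C9). C1'–C4' map onto a squarate and C5'–C6' onto a methoxyvinyl unit; this is what allows the ring expansion.
2. Retrosynthetic cuts, in order: O–tBu at C2'; ring bond C4'–C5' (six-membered ring back to a cyclobutenone); C1'–C6' (vinyllithium addition); C11–C3' (alkyllithium plus di-tert-butyl squarate); then C9–C10 and C7–C8 of ring B (Diels–Alder of a ring-A diene with tiglaldehyde).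
3. Forward order: ring A comes from 3-methylcyclohexenone, ring B is closed by the cycloaddition, C11 is joined to the squarate, the methoxyvinyl unit is added, and the quinone ring is formed last.
4. Stereochemistry: an enantioselective ketone reduction sets a temporary carbinol at C4. It steers the diene face, the cycloaddition sets C8, C9 and C10, a hydroxyl-directed hydrogenation sets C5, and the C4 carbinol is then erased as the methylene.

Key step: step 15

Numbering: decalin C1–C10 (ring A: C1–C5 and C10; ring B: C5–C10), C11 = CH2 on C9, β = face of the C10 methyl. DecCH2 = [(1R,2S,4aS,8aS)-1,2,8a-trimethyl-5-methylidenedecahydronaphthalen-1-yl]methyl, the side chain of the target.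
Assumption: the sense of the reduction in step 2 follows the usual model with the iodoalkenyl arm as the large group (if the other carbinol formed, the mirror-image catalyst would be used); bromide 21 is carried on as the Z isomer.

**Step 1**
Reactants: 1 3-methylcyclohex-2-en-1-one
Product: 2 2-iodo-3-methylcyclohex-2-en-1-one
Conditions: I2, pyridine, CH2Cl2, 0 °C → rt
Reagents that add atoms: iodine, II
Why: α-Iodination of an enone through reversible conjugate addition of pyridine, iodination of the resulting enolate and elimination is a standard way to 2-iodocyclohexenones and places the halogen that the later coupling needs.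

**Step 2**
Reactants: 2 2-iodo-3-methylcyclohex-2-en-1-one
Product: 3 (S)-2-iodo-3-methylcyclohex-2-en-1-ol
Conditions: (R)-2-methyl-CBS-oxazaborolidine (20 mol%), BH3·SMe2, THF, −20 °C
Reagents that add atoms: none
Why: Corey–Bakshi–Shibata reduction in which the iodoalkenyl arm plays the large group, so that the (R)-catalyst should deliver hydride to the face giving the (S)-carbinol, the single source of absolute configuration for the whole route.

**Step 3**
Reactants: 3 (S)-2-iodo-3-methylcyclohex-2-en-1-ol
Product: 4 (S)-tert-butyl[(2-iodo-3-methylcyclohex-2-en-1-yl)oxy]dimethylsilane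
Conditions: TBSCl, imidazole, DMF, rt
Reagents that add atoms: tert-butyldimethylsilyl chloride, CC(C)(C)[Si](C)(C)Cl
Why: Standard silylation of a secondary allylic alcohol, chosen because the bulky silyl ether later shields one diene face and survives the organometallic and Lewis-acidic steps.

**Step 4**
Reactants: 4 (S)-tert-butyl[(2-iodo-3-methylcyclohex-2-en-1-yl)oxy]dimethylsilane
Product: 5 (S)-tert-butyl[(2-ethenyl-3-methylcyclohex-2-en-1-yl)oxy]dimethylsilane
Conditions: CH2=CHSnBu3, Pd(PPh3)4 (5 mol%), CuI (10 mol%), CsF, DMF, 45 °C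
Reagents that add atoms: tributyl(vinyl)stannane, C=C[Sn](CCCC)(CCCC)CCCC
Why: Stille coupling of an alkenyl iodide with a vinylstannane, helped by CuI and fluoride for the hindered alkene, gives the semicyclic diene without touching the carbinol centre.

**Step 5**
Reactants: 5 (S)-silyloxy diene; 6 tiglaldehyde
Product: 7 4β-silyloxy octalin aldehyde (C5=C6; 8β-Me 9β-Me 10β-Me; 9α-CHO)
Conditions: 6 (3 equiv), Me2AlCl (0.5 equiv), CH2Cl2, −78 → −20 °C
Reagents that add atoms: none
Why: Lewis-acid-promoted Diels–Alder reaction in which the enal β-carbon bonds to the unsubstituted diene terminus C7 and the α-carbon to C10, the E geometry of 6 fixing the cis 8,9-dimethyl pair, the endo orientation of the complexed formyl group placing C11 trans to the C10 methyl, and approach anti to the pseudoaxial silyloxy group at C4 fixing the absolute sense.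

**Step 6**
Reactants: 7 4β-silyloxy octalin aldehyde
Product: 8 4β-silyloxy octalin 9α-methanol (C5=C6)
Conditions: NaBH4, MeOH, 0 °C
Reagents that add atoms: none
Why: Hydride reduction of the neopentyl aldehyde gives the primary alcohol that serves as directing group in the next step and as the handle for activating C11.

**Step 7**
Reactants: 8 4β-silyloxy octalin 9α-methanol
Product: 9 4β-silyloxy trans-decalin 9α-methanol (5α-H)
Conditions: H2 (1 atm), [Ir(cod)(PCy3)(py)]PF6 (10 mol%), CH2Cl2, rt
Reagents that add atoms: none
Why: Hydroxyl-directed hydrogenation with a cationic iridium catalyst, in which the α-oriented C11 hydroxyl binds the metal and delivers hydrogen to the α face of the hindered C5=C6 bond, setting the 5α-hydrogen and hence the trans ring fusion.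

**Step 8**
Reactants: 9 4β-silyloxy trans-decalin 9α-methanol
Product: 11 4β-silyloxy C11 iodide, via C11 triflate 10 (not isolated)
Conditions: Tf2O, pyridine, CH2Cl2, −20 °C; then n-Bu4NI, 0 → 40 °C
Reagents that add atoms: tetrabutylammonium iodide, CCCC[N+](CCCC)(CCCC)CCCC.[I-]
Why: Sulfonate displacement (SN2) at a neopentyl carbon, made workable by the triflate leaving group and by the absence of any β-hydrogen that could eliminate.

**Step 9**
Reactants: 11 4β-silyloxy C11 iodide
Product: 12 4β-hydroxy C11 iodide
Conditions: n-Bu4NF, THF, 45 °C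
Reagents that add atoms: none
Why: Fluoride-induced desilylation, to which the neopentyl iodide is inert because it can neither be displaced readily nor eliminated.

**Step 10**
Reactants: 12 4β-hydroxy C11 iodide
Product: 13 4-oxo C11 iodide
Conditions: Dess–Martin periodinane, NaHCO3, CH2Cl2, 0 °C → rt
Reagents that add atoms: none
Why: Dess–Martin oxidation under buffered, near-neutral conditions converts the axial carbinol into the ketone without epimerising the adjacent ring-fusion centre C5.

**Step 11**
Reactants: 13 4-oxo C11 iodide
Product: 14 4-methylene C11 iodide (DecCH2–I)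
Conditions: Cp2TiMe2, toluene/THF, 65 °C, dark
Reagents that add atoms: dimethyltitanocene, C[Ti](C)(C1C=CC=C1)C1C=CC=C1
Why: Petasis methylenation, in which a titanium methylidene formed on heating adds to the carbonyl and cycloreverts to the alkene, is non-basic and therefore keeps the enolisable C5 centre and the alkyl iodide intact.

**Step 12**
Reactants: 14 DecCH2–I; 15 di-tert-butyl squarate
Product: 19 3-tert-butoxy-4-(DecCH2)cyclobut-3-ene-1,2-dione, via alkyllithium 16 (not isolated), via lithium alkoxide adduct 17 (not isolated), via adduct trifluoroacetate 18 (not isolated)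
Conditions: t-BuLi (2.1 equiv), Et2O/pentane, −78 °C; 15, THF, −78 °C; then (CF3CO)2O, −78 → 0 °C; aq NaHCO3
Reagents that add atoms: none
Why: Lithium–iodine exchange of a primary iodide, 1,2-addition of the alkyllithium to one squarate carbonyl and trifluoroacetic-anhydride-induced rearrangement with loss of one tert-butyl group is the established entry to 3-alkyl-4-alkoxycyclobutenediones, and at −78 °C the 5-hexenyl-type lithium reagent should not cyclise onto the methylene.

**Step 13**
Reactants: 20 bromoacetaldehyde dimethyl acetal
Product: 21 (Z)-1-bromo-2-methoxyethene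
Conditions: Me3SiOTf, i-Pr2NEt, CH2Cl2, −20 °C → rt; fractional distillation
Reagents that add atoms: none
Why: Silyl-triflate-mediated elimination of methanol from an acetal (oxocarbenium formation, then deprotonation by the hindered amine) gives the bromo enol ether, the Z isomer being favoured for ethenes with heteroatoms on both carbons.

**Step 14**
Reactants: 19 3-tert-butoxy-4-(DecCH2)cyclobut-3-ene-1,2-dione; 21 (Z)-1-bromo-2-methoxyethene
Product: 23 3-tert-butoxy-4-hydroxy-4-[(Z)-2-methoxyethenyl]-2-(DecCH2)cyclobut-2-en-1-one, via (Z)-2-methoxyvinyllithium 22 (not isolated)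
Conditions: 21, t-BuLi (2 equiv per 21), THF/Et2O, −78 °C; then 19, −78 °C; aq NH4Cl
Reagents that add atoms: none
Why: Lithium–bromine exchange with retention gives the Z vinyllithium (stable because lithium and methoxy are cis and cannot undergo anti elimination), which adds 1,2 to the more electrophilic carbonyl next to the tert-butoxy-bearing carbon, the other carbonyl being deactivated as a vinylogous ester, and the new carbinol centre forms as an epimer mixture that is of no consequence.

**Step 15**
Reactants: 23 3-tert-butoxy-4-hydroxy-4-[(Z)-2-methoxyethenyl]-2-(DecCH2)cyclobut-2-en-1-one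
Product: 24 2-tert-butoxy-5-methoxy-3-(DecCH2)benzene-1,4-diol
Conditions: toluene (degassed, dilute), 110 °C
Reagents that add atoms: none
Why: Heating opens the cyclobutenone by conrotatory 4π electrocyclic cleavage of the bond between the carbonyl carbon and the carbinol carbon, the hydroxyl rotating outward so that the methoxyvinyl group ends up cis to the new ketene. The resulting dienylketene closes by thermal disrotatory 6π electrocyclisation, the ketene carbon bonding to the methoxy-bearing vinyl carbon (the one new C–C bond, closing the six-membered carbocycle), and the cyclohexadienone tautomerises to the hydroquinone. The closest known reaction type is the Moore-type ring expansion of 4-alkenyl-4-hydroxycyclobutenones. No stereocentre is created, and both carbinol epimers of 23 converge on 24. The selectivity needed is the outward rotation of the hydroxyl, secured by its donor character, together with the substituent order already fixed in steps 12 and 14. The neutral, reagent-free conditions leave the C4 methylene and the tert-butyl ether untouched.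

**Step 16**
Reactants: 24 2-tert-butoxy-5-methoxy-3-(DecCH2)benzene-1,4-diol
Product: 25 2-tert-butoxy-5-methoxy-3-(DecCH2)cyclohexa-2,5-diene-1,4-dione
Conditions: Ag2O, Na2SO4, Et2O, rt
Reagents that add atoms: none
Why: Oxidation of a hydroquinone to the 1,4-benzoquinone with Ag2O is mild and neutral and leaves the alkene and both ethers in place.

**Step 17**
Reactants: 25 2-tert-butoxy-5-methoxy-3-(DecCH2)cyclohexa-2,5-diene-1,4-dione
Product: 26 2-hydroxy-5-methoxy-3-(DecCH2)cyclohexa-2,5-diene-1,4-dione (target)
Conditions: CF3CO2H (5 equiv), CH2Cl2, 0 °C, short contact; pH 7 buffer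
Reagents that add atoms: none
Why: Acidolysis of the tert-butyl ether of a vinylogous acid (protonation at the quinone carbonyl, loss of the tert-butyl cation as isobutene) is much faster than protonation of the isolated methylene, so a short cold exposure should release the hydroxyquinone.

**Compound list**
1 | 3-methylcyclohex-2-en-1-one | CC1=CC(=O)CCC1 | starting material
2 | 2-iodo-3-methylcyclohex-2-en-1-one | CC1=C(I)C(=O)CCC1 | intermediate
3 | (S)-2-iodo-3-methylcyclohex-2-en-1-ol | O[C@H]1CCCC(C)=C1I | intermediate
4 | (S)-tert-butyl[(2-iodo-3-methylcyclohex-2-en-1-yl)oxy]dimethylsilane | CC(C)(C)[Si](C)(C)O[C@H]1CCCC(C)=C1I | intermediate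
5 | (S)-tert-butyl[(2-ethenyl-3-methylcyclohex-2-en-1-yl)oxy]dimethylsilane | CC(C)(C)[Si](C)(C)O[C@H]1CCCC(C)=C1C=C | intermediate
6 | tiglaldehyde, (E)-2-methylbut-2-enal | C/C=C(\C)C=O | starting material
7 | octalin aldehyde: C5=C6, 4β-OTBS, 8β-Me, 9β-Me, 9α-CHO (C11), 10β-Me | CC(C)(C)[Si](C)(C)O[C@H]1CCC[C@@]2(C)C1=CC[C@H](C)[C@@]2(C)C=O | intermediate
8 | octalin alcohol: as 7 with 9α-CH2OH | CC(C)(C)[Si](C)(C)O[C@H]1CCC[C@@]2(C)C1=CC[C@H](C)[C@@]2(C)CO | intermediate
9 | trans-decalin alcohol: 4β-OTBS, 5α-H, 8β-Me, 9β-Me, 9α-CH2OH, 10β-Me | CC(C)(C)[Si](C)(C)O[C@H]1CCC[C@@]2(C)[C@H]1CC[C@H](C)[C@@]2(C)CO | intermediate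
10 | C11 triflate of 9 | CC(C)(C)[Si](C)(C)O[C@H]1CCC[C@@]2(C)[C@H]1CC[C@H](C)[C@@]2(C)COS(=O)(=O)C(F)(F)F | intermediate (not isolated)
11 | C11 iodide: as 9 with 9α-CH2I | CC(C)(C)[Si](C)(C)O[C@H]1CCC[C@@]2(C)[C@H]1CC[C@H](C)[C@@]2(C)CI | intermediate
12 | 4β-hydroxy C11 iodide | O[C@H]1CCC[C@@]2(C)[C@H]1CC[C@H](C)[C@@]2(C)CI | intermediate
13 | 4-oxo C11 iodide | O=C1CCC[C@@]2(C)[C@H]1CC[C@H](C)[C@@]2(C)CI | intermediate
14 | 4-methylene C11 iodide, DecCH2–I | C=C1CCC[C@@]2(C)[C@H]1CC[C@H](C)[C@@]2(C)CI | intermediate
15 | di-tert-butyl squarate, 3,4-di-tert-butoxycyclobut-3-ene-1,2-dione | CC(C)(C)OC1=C(OC(C)(C)C)C(=O)C1=O | starting material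
16 | DecCH2–Li | C=C1CCC[C@@]2(C)[C@H]1CC[C@H](C)[C@@]2(C)C[Li] | intermediate (not isolated)
17 | 2,3-di-tert-butoxy-4-(DecCH2)-4-(lithiooxy)cyclobut-2-en-1-one, epimer mixture at the new carbinol carbon | C=C1CCC[C@@]2(C)[C@H]1CC[C@H](C)[C@@]2(C)CC1(O[Li])C(OC(C)(C)C)=C(OC(C)(C)C)C1=O | intermediate (not isolated)
18 | O-trifluoroacetate of adduct 17 | C=C1CCC[C@@]2(C)[C@H]1CC[C@H](C)[C@@]2(C)CC1(OC(=O)C(F)(F)F)C(OC(C)(C)C)=C(OC(C)(C)C)C1=O | intermediate (not isolated)
19 | 3-tert-butoxy-4-(DecCH2)cyclobut-3-ene-1,2-dione | C=C1CCC[C@@]2(C)[C@H]1CC[C@H](C)[C@@]2(C)CC1=C(OC(C)(C)C)C(=O)C1=O | intermediate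
20 | bromoacetaldehyde dimethyl acetal, 2-bromo-1,1-dimethoxyethane | COC(CBr)OC | starting material
21 | (Z)-1-bromo-2-methoxyethene | CO/C=C\Br | intermediate
22 | (Z)-2-methoxyvinyllithium | CO/C=C\[Li] | intermediate (not isolated)
23 | 3-tert-butoxy-4-hydroxy-4-[(Z)-2-methoxyethenyl]-2-(DecCH2)cyclobut-2-en-1-one, both carbinol epimers | C=C1CCC[C@@]2(C)[C@H]1CC[C@H](C)[C@@]2(C)CC1=C(OC(C)(C)C)C(O)(/C=C\OC)C1=O | intermediate
24 | 2-tert-butoxy-5-methoxy-3-(DecCH2)benzene-1,4-diol | C=C1CCC[C@@]2(C)[C@H]1CC[C@H](C)[C@@]2(C)Cc1c(OC(C)(C)C)c(O)cc(OC)c1O | intermediate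
25 | 2-tert-butoxy-5-methoxy-3-(DecCH2)cyclohexa-2,5-diene-1,4-dione | C=C1CCC[C@@]2(C)[C@H]1CC[C@H](C)[C@@]2(C)CC1=C(OC(C)(C)C)C(=O)C=C(OC)C1=O | intermediate
26 | 2-hydroxy-5-methoxy-3-{[(1R,2S,4aS,8aS)-1,2,8a-trimethyl-5-methylidenedecahydronaphthalen-1-yl]methyl}cyclohexa-2,5-diene-1,4-dione | C=C1CCC[C@@]2(C)[C@H]1CC[C@H](C)[C@@]2(C)CC1=C(O)C(=O)C=C(OC)C1=O | target

**Step count**
Total steps: 17. Longest linear sequence: 16 steps (steps 1–12 and 14–17); step 13 prepares reagent 21.

**Steps most likely to fail**

Step 5 (cycloaddition). Two fully substituted carbons must be joined, and the methyl on the diene terminus C10 hinders the s-cis geometry, so the reaction may stall. Bond formation may also become stepwise, which would erode the endo preference and the cis relationship of the 8- and 9-methyls. The Lewis acid may also ionise the allylic silyl ether.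

The fallback is an ionic Diels–Alder reaction, which replaces the complexed aldehyde by a cationic two-carbon partner. It sets out from diene 5 and aldehyde 6. Aldehyde 6 is condensed with ethylene glycol (p-TsOH, benzene, water removal) to 2-[(E)-but-2-en-2-yl]-1,3-dioxolane F1. With catalytic Me3SiOTf in CH2Cl2 at −78 °C this acetal opens to an alkoxy-substituted allyl cation, far more electrophilic than the aluminium-bound enal, which should add to 5 and reclose to the dioxolane adduct F2. Hydrolysis with pyridinium p-toluenesulfonate in aqueous acetone then returns the route at aldehyde 7.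

Step 8 (substitution at C11). Iodide may attack the doubly hindered neopentyl carbon too slowly, so that the triflate decomposes or rearranges by alkyl shift before it is displaced.

The fallback changes both the nucleophile and the way the organolithium is made. It sets out from alcohol 9 (through triflate 10).
- Sodium thiophenolate in DMF, a much stronger nucleophile than iodide, should give the C11 phenyl sulfide with 4β-OTBS F3.
- Desilylation with n-Bu4NF gives the 4β-hydroxy sulfide F4.
- Swern oxidation gives the 4-oxo sulfide F5.
- Petasis methylenation gives the 4-methylene sulfide F6.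
- Reductive lithiation of F6 with lithium 4,4'-di-tert-butylbiphenylide in THF at −78 °C cleaves the C–S bond and returns the route at alkyllithium 16, which is used as in step 12.

Step 17 (release of the hydroxyl). Protonation of the exocyclic methylene may compete, leading to migration of the double bond into the ring or to cationic closure onto a quinone oxygen.

The fallback avoids Brønsted acid. It sets out from quinone 25. Me3SiOTf and 2,6-lutidine in CH2Cl2 at −20 °C silylate the quinone carbonyl of the vinylogous ester and expel isobutene under buffered conditions, giving the trimethylsilyl ether of the target F7. Aqueous work-up cleaves the silyl ether and returns the route at target 26.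

**Further compounds**
F1 | step 5 | 2-[(E)-but-2-en-2-yl]-1,3-dioxolane | C/C=C(\C)C1OCCO1
F2 | step 5 | dioxolane acetal of aldehyde 7 | CC(C)(C)[Si](C)(C)O[C@H]1CCC[C@@]2(C)C1=CC[C@H](C)[C@@]2(C)C1OCCO1
F3 | step 8 | C11 phenyl sulfide with 4β-OTBS | CC(C)(C)[Si](C)(C)O[C@H]1CCC[C@@]2(C)[C@H]1CC[C@H](C)[C@@]2(C)CSc1ccccc1
F4 | step 8 | 4β-hydroxy C11 phenyl sulfide | O[C@H]1CCC[C@@]2(C)[C@H]1CC[C@H](C)[C@@]2(C)CSc1ccccc1
F5 | step 8 | 4-oxo C11 phenyl sulfide | O=C1CCC[C@@]2(C)[C@H]1CC[C@H](C)[C@@]2(C)CSc1ccccc1
F6 | step 8 | 4-methylene C11 phenyl sulfide | C=C1CCC[C@@]2(C)[C@H]1CC[C@H](C)[C@@]2(C)CSc1ccccc1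
F7 | step 17 | trimethylsilyl ether of target 26 | C=C1CCC[C@@]2(C)[C@H]1CC[C@H](C)[C@@]2(C)CC1=C(O[Si](C)(C)C)C(=O)C=C(OC)C1=O
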